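All constants stand for no real mixture.

You asked for a quick number and guessed that the free base charge would move the answer. I reckoned it like this.

common to all: electrophile 0.40 M; nucleophile 0.520 M; time 2.0 h
- Wednesday's: free base 0.270 M
- Thursday's: free base 0.120 M
- Sunday's: free base 0.180 M

    electrophile + nucleophile → acid set free + target (k1 = 0.0195 /M/min)
    nucleophile + acid set free ⇌ protonated nucleophile, settled at all times (K2 = 187 /M)
    2 electrophile → self-condensation product (k3 = 1.55 × 10⁻⁵ /M/min)
    electrophile + target → side product (k4 = 0.0895 /M/min)
    acid set free + free base ⇌ salt of the base, settled at all times (K5 = 6200 /M)
    free base + target → over-reaction product (k6 = 0.141 /M/min)

- part of the electrophile that has reacted at the end, Wednesday's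
- part of the electrophile that has reacted at the end, Thursday's
- part of the electrophile that has reacted at the end, Sunday's
- what raising the concentration of free base from its lowest to its highest value here does to the part of the electrophile that has reacted (changes below 5 percentage points count as none) (it falls / no change / it rises)

I began with the easy step. One turn of step 1 spends one electrophile and makes one target. That target then forks: a second electrophile takes it to side product, or free base takes it to over-reaction product. An even fork was my zero, at 1.5 electrophile units per turn. The spend number, electrophile units gone per turn of step 1, is one plus the side-product share k4[electrophile]/(k4[electrophile] + k6[free base]). At charge it came to 1.48 for Wednesday's, 1.68 for Thursday's and 1.59 for Sunday's.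

I treated the loss of electrophile as pseudo-first-order, with [nucleophile] held at charge. That gave about 0.225 M of turns for Wednesday's, 0.207 M for Thursday's and 0.216 M for Sunday's. Free base has the larger binding constant for acid than nucleophile has. My estimated turns for Thursday's exceeded its free base charge, and those for Sunday's exceeded its own, so in those two reckonings I let the excess acid take nucleophile too. Using mean [nucleophile], I committed to 75.7% for Wednesday's, 76.9% for Thursday's and 76.8% for Sunday's. By the stated margin, my estimate was no change.

The forecast gave 82.5%, 85% and 84%, each above mine , with no change: “the net effect is a slight fall of only two or three points”.

The simulation gave 72.9%, 74.6% and 74.3%, so no change, at −1.7 percentage points from the lowest to the highest free base charge.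

The forecast's figures are what [nucleophile] held at its charge gives, but Wednesday's had 54% of its nucleophile still unbound at the end. Counting turns as target plus over-reaction product plus half the side-product units, Wednesday's read 1.44 units per turn at 2.0 h, against my 1.48. The same flask read at 8.0 h had 97.9% of its electrophile reacted, with 6.99% as target, 24.4% as over-reaction product and 66.4% as side product, which reads 1.52 units per turn.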